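**Plan**

- Ring numbering used throughout: C1 (CH–OBz), C2=C3 (C3 carries CO2H), C4, C5, C6 (epoxide CH), C7 (epoxide C–CH3), C8–C10 (three CH2), C11 (CMe2).
- Retrosynthesis: unmask CO2H from a fluoride-labile 2-(trimethylsilyl)ethyl (TMSE) ester. Take the epoxide oxygen off C6/C7 to leave an E-alkene. Cut the ring bond C7–C8, then C2=C3 (Wittig) and C3–C4 (ylide alkylation).
- Enabling feature: C7 is the methyl-bearing end of a masked E-trisubstituted alkene, and C8 opens an unfunctionalised (CH2)3 run that ends at quaternary C11. C7–C8 is therefore an sp2–sp3 bond between an (E)-2-iodoalkene and the anti-Markovnikov borane of a terminal alkene. The ring-cis C2=C3 enoate and the C11 gem-dimethyl group fold the chain.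
- Forward: two fragments (C1 and C8–C11 from 2,2-dimethylpent-4-enal; C3–C7 from pent-3-yn-1-ol and a TMSE ester ylide) are joined at C2=C3 to an acyclic iodotriene. One-pot hydroboration and intramolecular B-alkyl Suzuki-Miyaura coupling closes the eleven-membered ring. The oxirane ring follows, then the acid is freed.
- Stereochemistry: C1 comes from an organocatalytic alpha-benzoyloxylation, which also installs the benzoate. C2=C3 comes from the stabilised-ylide Wittig. E-C6=C7 comes from syn-hydrozirconation and is carried through the coupling with retention. C6/C7 (R,R) come from a catalyst-controlled Shi epoxidation.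

Key step: step 8

Remark: the sense of induction in step 2 is assumed to follow the steric-shielding model of 2-substituted pyrrolidine enamines (S catalyst gives S aldehyde). The R catalyst would serve if the opposite sense were found.

**Step 1**
Reactants: 1 2,2-dimethylpent-4-enal
Product: 3 3,3-dimethylhex-5-enal, via enol ether 2 (not isolated)
Conditions: MeOCH2PPh3Cl, KOtBu, THF, 0 °C to rt; then 2 M HCl, THF, rt
Reagents that add atoms: (methoxymethyl)triphenylphosphonium chloride, COC[P+](c1ccccc1)(c1ccccc1)c1ccccc1.[Cl-]; water, O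
Why: Wittig methoxymethylenation of the non-enolisable aldehyde followed by acid hydrolysis of the enol ether is the standard one-carbon aldehyde homologation; it creates the enolisable CH2 (future C1) that step 2 needs, and no stereocentre is formed.

**Step 2**
Reactants: 3 3,3-dimethylhex-5-enal
Product: 4 (2S)-3,3-dimethyl-1-oxohex-5-en-2-yl benzoate
Conditions: (PhCO2)2, (S)-2-tritylpyrrolidine (10 mol %), hydroquinone (10 mol %), THF, rt
Reagents that add atoms: dibenzoyl peroxide, O=C(OOC(=O)c1ccccc1)c1ccccc1
Why: In this organocatalytic enamine alpha-benzoyloxylation the E-enamine of 3 attacks a peroxide oxygen from the face not covered by the trityl group, which should set C1 as S in 4 (R in the target after the change of substituent priorities) and delivers the benzoate of the target directly, beta-quaternary aldehydes being accepted in enamine alpha-heterofunctionalisation.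

**Step 3**
Reactants: 5 pent-3-yn-1-ol
Product: 7 (3E)-4-iodopent-3-en-1-ol, via alkenylzirconocene 6 (not isolated)
Conditions: Cp2ZrHCl (2.5 equiv), THF, rt to 45 °C; then I2, THF, 0 °C
Reagents that add atoms: Cp2ZrHCl, [H][Zr](Cl)(C1C=CC=C1)C1C=CC=C1 (zirconium stays only in 6); iodine, II
Why: In the hydrozirconation-iodinolysis with the Schwartz reagent, syn addition of Zr–H (equilibrated by excess reagent to place zirconium on the less hindered, methyl-bearing carbon) and iodinolysis with retention should give the E-iodoalkene, the first equivalent of reagent only turning OH into the zirconium alkoxide.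

**Step 4**
Reactants: 7 (3E)-4-iodopent-3-en-1-ol
Product: 8 (2E)-2,5-diiodopent-2-ene
Conditions: I2, PPh3, imidazole, CH2Cl2, 0 °C
Reagents that add atoms: iodine, II
Why: Appel-type iodination replaces the primary OH by SN2 displacement of the oxyphosphonium group and leaves the alkenyl iodide and its geometry untouched.

**Step 5**
Reactants: 9 (triphenylphosphoranylidene)ketene (Bestmann ylide); 10 2-(trimethylsilyl)ethanol
Product: 11 2-(trimethylsilyl)ethyl (triphenylphosphoranylidene)acetate
Conditions: toluene, 110 °C
Reagents that add atoms: none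
Why: Addition of an alcohol across the cumulated C=C=O unit of the Bestmann ylide is the known direct entry to stabilised ester ylides and installs the fluoride-labile ester without any by-product.

**Step 6**
Reactants: 11 2-(trimethylsilyl)ethyl (triphenylphosphoranylidene)acetate; 8 (2E)-2,5-diiodopent-2-ene
Product: 13 2-(trimethylsilyl)ethyl (5E)-6-iodo-2-(triphenylphosphoranylidene)hept-5-enoate, via phosphonium iodide 12 (not isolated)
Conditions: MeCN, 80 °C; then 1 M NaOH, CH2Cl2, 0 °C
Reagents that add atoms: none
Why: C-alkylation of a stabilised ylide by the primary iodide (SN2, the sp2 C–I bond being inert) forms C3–C4, and deprotonation of the salt gives the alpha-branched ylide; transylidation should not stall the alkylation because the alkylated ylide is the stronger base.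

**Step 7**
Reactants: 4 (2S)-3,3-dimethyl-1-oxohex-5-en-2-yl benzoate; 13 2-(trimethylsilyl)ethyl (5E)-6-iodo-2-(triphenylphosphoranylidene)hept-5-enoate
Product: 14 2-(trimethylsilyl)ethyl (2E,4R)-4-(benzoyloxy)-2-[(3E)-4-iodopent-3-en-1-yl]-5,5-dimethylocta-2,7-dienoate
Conditions: toluene, 80 °C
Reagents that add atoms: none
Why: The Wittig olefination with an alpha-branched stabilised ylide under neutral, salt-free conditions is reliably E-selective (ester trans to C1, hence C1 and C4 cis as the ring requires), and the absence of added base should spare the alpha-benzoyloxy stereocentre from epimerisation.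

**Step 8**
Reactants: 14 2-(trimethylsilyl)ethyl (2E,4R)-4-(benzoyloxy)-2-[(3E)-4-iodopent-3-en-1-yl]-5,5-dimethylocta-2,7-dienoate
Product: 16 2-(trimethylsilyl)ethyl (1E,3R,8E)-3-(benzoyloxy)-4,4,8-trimethylcycloundeca-1,8-diene-1-carboxylate, via B-alkyl-9-BBN borane 15 (not isolated)
Conditions: 9-BBN-H (1.3 equiv), THF, 0 °C to rt; then slow addition (12 h) to PdCl2(dppf) (15 mol %), AsPh3 (30 mol %), Cs2CO3, DMF/THF/H2O, 50 °C, final 1 mM
Reagents that add atoms: 9-borabicyclo[3.3.1]nonane (9-BBN-H), B1C2CCCC1CCC2 (its boron framework stays only in 15; 16 keeps one hydrogen)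
Why: 9-BBN-H adds anti-Markovnikov to the only monosubstituted alkene (C8=C9) and leaves the iodoalkene, the enoate and both esters alone, which turns the unfunctionalised C8 terminus into a primary alkyl donor. Zerovalent palladium inserts into C7–I with retention, the base-activated borate hands C8 over to divalent palladium, and reductive elimination forms C7–C8; this is an intramolecular B-alkyl Suzuki-Miyaura coupling, a reaction type established for closing medium and large carbocycles. The eleven-membered carbocycle closes by C(sp3)–C(sp2) reductive elimination from a twelve-membered alkyl(alkenyl)palladacycle with C6=C7 becoming endocyclic, and no smaller ring can compete because palladium on C7 stands trans to the C5 chain, so a Heck attack on C2=C3 would need a trans double bond in a five- or six-membered ring. No stereocentre is created: the E geometry of C6=C7 is carried over from 14 by stereoretentive oxidative addition and reductive elimination, and C1 is untouched. Cyclisation must beat oligomerisation and beta-hydride elimination, which is served by pseudo-high dilution, by the wide-bite-angle dppf ligand and by two turn elements of the chain, the C11 gem-dimethyl group and the ring-cis C2=C3 enoate that point both arms to the same side. A two-electron transmetalation is chosen on purpose, since a free C8 radical (as in reductive nickel couplings of the corresponding iodide) would close 6-exo onto C2 of the enoate.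

**Step 9**
Reactants: 16 2-(trimethylsilyl)ethyl (1E,3R,8E)-3-(benzoyloxy)-4,4,8-trimethylcycloundeca-1,8-diene-1-carboxylate
Product: 17 2-(trimethylsilyl)ethyl (1R,4E,6R,11R)-6-(benzoyloxy)-7,7,11-trimethyl-12-oxabicyclo[9.1.0]dodec-4-ene-4-carboxylate
Conditions: 1,2:4,5-di-O-isopropylidene-beta-D-erythro-hexo-2,3-diulo-2,6-pyranose (Shi ketone from D-fructose, 30 mol %), KHSO5 (as 2KHSO5·KHSO4·K2SO4), K2CO3, Na2B4O7 buffer (pH 10.5), Bu4NHSO4, MeCN/CH2(OMe)2/H2O, 0 °C
Reagents that add atoms: potassium peroxymonosulfate KHSO5, [K+].[O-]S(=O)(=O)OO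
Why: In the Shi asymmetric epoxidation the chiral dioxirane attacks only the electron-rich E-trisubstituted C6=C7 bond (the C2=C3 enoate is too electron-poor) through the spiro transition state that gives R,R-epoxides from E-alkenes, and because the two faces of C6=C7 are offered by ring conformers that interconvert by rotation of the alkene through the eleven-membered ring, the catalyst should be able to choose the face and set C6 and C7 together.

**Step 10**
Reactants: 17 2-(trimethylsilyl)ethyl (1R,4E,6R,11R)-6-(benzoyloxy)-7,7,11-trimethyl-12-oxabicyclo[9.1.0]dodec-4-ene-4-carboxylate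
Product: 19 (1R,4E,6R,11R)-6-(benzoyloxy)-7,7,11-trimethyl-12-oxabicyclo[9.1.0]dodec-4-ene-4-carboxylic acid, via tetrabutylammonium carboxylate 18 (not isolated)
Conditions: Bu4NF, THF, 0 °C to rt; then pH 4 phosphate buffer (H3PO4/NaH2PO4), 0 °C
Reagents that add atoms: tetrabutylammonium fluoride, CCCC[N+](CCCC)(CCCC)CCCC.[F-] (its cation stays only in 18)
Why: Fluoride attack on silicon triggers the beta-fragmentation of the TMSE ester to ethene, Me3SiF and the carboxylate (standard silylethyl ester deprotection), conditions under which the benzoate, the enoate geometry and the trisubstituted epoxide should persist, and cold buffered protonation avoids acid-induced transannular opening of the oxirane.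

**Compound list**

1 | 2,2-dimethylpent-4-enal | C=CCC(C)(C)C=O | starting material
2 | 1-methoxy-3,3-dimethylhexa-1,5-diene (E/Z enol ether) | C=CCC(C)(C)C=COC | intermediate
3 | 3,3-dimethylhex-5-enal | C=CCC(C)(C)CC=O | intermediate
4 | (2S)-3,3-dimethyl-1-oxohex-5-en-2-yl benzoate | O=C[C@@H](OC(=O)c1ccccc1)C(C)(C)CC=C | intermediate
5 | pent-3-yn-1-ol | CC#CCCO | starting material
6 | (E)-Cp2ClZr–C(CH3)=CH–CH2CH2–O–ZrClCp2 (alkenylzirconocene alkoxide) | C/C(=C\CCO[Zr](Cl)(C1C=CC=C1)C1C=CC=C1)[Zr](Cl)(C1C=CC=C1)C1C=CC=C1 | intermediate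
7 | (3E)-4-iodopent-3-en-1-ol | OCC/C=C(\C)I | intermediate
8 | (2E)-2,5-diiodopent-2-ene | ICC/C=C(\C)I | intermediate
9 | (triphenylphosphoranylidene)ketene | O=C=C=P(c1ccccc1)(c1ccccc1)c1ccccc1 | starting material
10 | 2-(trimethylsilyl)ethanol | C[Si](C)(C)CCO | starting material
11 | 2-(trimethylsilyl)ethyl (triphenylphosphoranylidene)acetate | C[Si](C)(C)CCOC(=O)C=P(c1ccccc1)(c1ccccc1)c1ccccc1 | intermediate
12 | [(5E)-6-iodo-1-oxo-1-[2-(trimethylsilyl)ethoxy]hept-5-en-2-yl]triphenylphosphonium iodide (racemic at C2) | C[Si](C)(C)CCOC(=O)C(CC/C=C(\C)I)[P+](c1ccccc1)(c1ccccc1)c1ccccc1.[I-] | intermediate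
13 | 2-(trimethylsilyl)ethyl (5E)-6-iodo-2-(triphenylphosphoranylidene)hept-5-enoate | C[Si](C)(C)CCOC(=O)C(CC/C=C(\C)I)=P(c1ccccc1)(c1ccccc1)c1ccccc1 | intermediate
14 | 2-(trimethylsilyl)ethyl (2E,4R)-4-(benzoyloxy)-2-[(3E)-4-iodopent-3-en-1-yl]-5,5-dimethylocta-2,7-dienoate | C=CCC(C)(C)[C@H](OC(=O)c1ccccc1)/C=C(\CC/C=C(\C)I)C(=O)OCC[Si](C)(C)C | intermediate
15 | 2-(trimethylsilyl)ethyl (2E,4R)-4-(benzoyloxy)-8-(9-borabicyclo[3.3.1]nonan-9-yl)-2-[(3E)-4-iodopent-3-en-1-yl]-5,5-dimethyloct-2-enoate | C1CC2CCCC(C1)B2CCCC(C)(C)[C@H](OC(=O)c1ccccc1)/C=C(\CC/C=C(\C)I)C(=O)OCC[Si](C)(C)C | intermediate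
16 | 2-(trimethylsilyl)ethyl (1E,3R,8E)-3-(benzoyloxy)-4,4,8-trimethylcycloundeca-1,8-diene-1-carboxylate | CC1(C)CCC/C(C)=C/CC/C(C(=O)OCC[Si](C)(C)C)=C\[C@H]1OC(=O)c1ccccc1 | intermediate
17 | 2-(trimethylsilyl)ethyl (1R,4E,6R,11R)-6-(benzoyloxy)-7,7,11-trimethyl-12-oxabicyclo[9.1.0]dodec-4-ene-4-carboxylate | CC1(C)CCC[C@@]2(C)O[C@@H]2CC/C(C(=O)OCC[Si](C)(C)C)=C\[C@H]1OC(=O)c1ccccc1 | intermediate
18 | tetrabutylammonium (1R,4E,6R,11R)-6-(benzoyloxy)-7,7,11-trimethyl-12-oxabicyclo[9.1.0]dodec-4-ene-4-carboxylate | CC1(C)CCC[C@@]2(C)O[C@@H]2CC/C(C(=O)[O-])=C\[C@H]1OC(=O)c1ccccc1.CCCC[N+](CCCC)(CCCC)CCCC | intermediate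
19 | (1R,4E,6R,11R)-6-(benzoyloxy)-7,7,11-trimethyl-12-oxabicyclo[9.1.0]dodec-4-ene-4-carboxylic acid | CC1(C)CCC[C@@]2(C)O[C@@H]2CC/C(C(=O)O)=C\[C@H]1OC(=O)c1ccccc1 | target

**Step count and risks**

Total step count: 10. Longest linear sequence: 7 steps (3, 4, 6, 7, 8, 9, 10).

Steps most likely to fail:

1. **Step 8.**
   - Transannular strain in the closing eleven-membered ring may let intermolecular coupling to oligomers win.
   - Slow ring closure may give way to protodeboronation or beta-hydride elimination.
   - Zerovalent palladium may ionise the allylic benzoate.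
   - The fallback sets out from 14 and comes back at 16. It closes the ring by metathesis at the neighbouring C8=C9 position and removes that helper alkene afterwards.
   - Stille coupling of 14 with tributyl(vinyl)stannane (Pd2(dba)3, AsPh3, NMP, rt) makes C7–C8 intermolecularly with retention. It should give 2-(trimethylsilyl)ethyl (2E,4R)-4-(benzoyloxy)-5,5-dimethyl-2-[(3E)-4-methylhexa-3,5-dien-1-yl]octa-2,7-dienoate F1.
   - Diene-ene ring-closing metathesis of the two monosubstituted vinyl termini follows (second-generation Grubbs catalyst RuCl2(=CHPh)(PCy3)(SIMes), toluene, high dilution, 80 °C). It should give 2-(trimethylsilyl)ethyl (1E,3R,8E)-3-(benzoyloxy)-4,4,8-trimethylcycloundeca-1,6,8-triene-1-carboxylate F2, in which the geometry of the new bond does not matter.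
   - Diimide (2-nitrobenzenesulfonyl hydrazide, Et3N, CH2Cl2, rt) should saturate the only disubstituted double bond and lead to 16.

2. **Step 9.**
   - The conformational bias of the ring, set by C1 and the gem-dimethyl group, may override the chiral dioxirane and direct the oxidant to the wrong face of C6=C7.
   - The fallback sets out from 16 and comes back at 17. It uses a halohydrin sequence, in which the oxygen ends on the face opposite to the one first attacked by the electrophile, so the same ring bias then works for the needed isomer.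
   - NBS in THF/H2O at 0 °C forms the bromonium ion on the exposed face of the electron-rich alkene, and water opens it anti at tertiary C7. This should give 2-(trimethylsilyl)ethyl (1E,3R,8R,9S)-3-(benzoyloxy)-9-bromo-8-hydroxy-4,4,8-trimethylcycloundec-1-ene-1-carboxylate F3.
   - K2CO3 in MeCN at rt then closes the oxirane by internal SN2 displacement with inversion at C6 to give 17.

3. **Step 2.**
   - The quaternary carbon next to the enamine carbon may slow the attack on the peroxide.
   - Radical decomposition of the peroxide, low conversion or erosion of enantiopurity of the sensitive alpha-acyloxy aldehyde could then take over.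
   - The fallback sets out from 3 and comes back at 14. It replaces O-acyl transfer by the smaller, more reactive nitroso electrophile and adds the benzoate later.
   - D-Proline-catalysed alpha-aminoxylation of 3 with nitrosobenzene (DMSO, rt; hydrogen-bond-directed delivery) should give (2S)-3,3-dimethyl-2-[(phenylamino)oxy]hex-5-enal F4.
   - F4 is trapped in the same flask by ylide 13 to give 2-(trimethylsilyl)ethyl (2E,4R)-2-[(3E)-4-iodopent-3-en-1-yl]-5,5-dimethyl-4-[(phenylamino)oxy]octa-2,7-dienoate F5.
   - N–O cleavage (Zn, AcOH/THF, 0 °C) should give 2-(trimethylsilyl)ethyl (2E,4R)-4-hydroxy-2-[(3E)-4-iodopent-3-en-1-yl]-5,5-dimethylocta-2,7-dienoate F6. This compound cannot lactonise because the ester is trans to C1.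
   - Benzoylation (BzCl, pyridine, DMAP, CH2Cl2) then leads to 14.

**Further compounds**

F1 | step 8 | 2-(trimethylsilyl)ethyl (2E,4R)-4-(benzoyloxy)-5,5-dimethyl-2-[(3E)-4-methylhexa-3,5-dien-1-yl]octa-2,7-dienoate | C=CCC(C)(C)[C@H](OC(=O)c1ccccc1)/C=C(\CC/C=C(\C)C=C)C(=O)OCC[Si](C)(C)C
F2 | step 8 | 2-(trimethylsilyl)ethyl (1E,3R,8E)-3-(benzoyloxy)-4,4,8-trimethylcycloundeca-1,6,8-triene-1-carboxylate | CC1(C)CC=C/C(C)=C/CC/C(C(=O)OCC[Si](C)(C)C)=C\[C@H]1OC(=O)c1ccccc1
F3 | step 9 | 2-(trimethylsilyl)ethyl (1E,3R,8R,9S)-3-(benzoyloxy)-9-bromo-8-hydroxy-4,4,8-trimethylcycloundec-1-ene-1-carboxylate | CC1(C)CCC[C@@](C)(O)[C@@H](Br)CC/C(C(=O)OCC[Si](C)(C)C)=C\[C@H]1OC(=O)c1ccccc1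
F4 | step 2 | (2S)-3,3-dimethyl-2-[(phenylamino)oxy]hex-5-enal | O=C[C@@H](ONc1ccccc1)C(C)(C)CC=C
F5 | step 2 | 2-(trimethylsilyl)ethyl (2E,4R)-2-[(3E)-4-iodopent-3-en-1-yl]-5,5-dimethyl-4-[(phenylamino)oxy]octa-2,7-dienoate | C=CCC(C)(C)[C@H](ONc1ccccc1)/C=C(\CC/C=C(\C)I)C(=O)OCC[Si](C)(C)C
F6 | step 2 | 2-(trimethylsilyl)ethyl (2E,4R)-4-hydroxy-2-[(3E)-4-iodopent-3-en-1-yl]-5,5-dimethylocta-2,7-dienoate | C=CCC(C)(C)[C@H](O)/C=C(\CC/C=C(\C)I)C(=O)OCC[Si](C)(C)C
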